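The plan closes the 20-membered ring last, at the diaryl ether between ring A (the trisubstituted ring whose ether carbon is para to its CH2CH2 arm) and the meta-phenylene ring B. The feature exploited is that the hydroxyl-bearing carbon of ring A is ortho to this ether carbon. In the precursor that carbon carries a formyl group, which activates the adjacent C–F bond for intramolecular SNAr by the ring-B phenoxide and is afterwards exchanged for OH by Dakin oxidation. Ring D is handled in the same way at the start. The cyclisation precursor is an open-chain fluoro dialdehyde phenol with both ethano bridges in place, built by Heck and Sonogashira couplings and one chemoselective hydrogenation.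

Key step: step 6

Remark: the target has no stereocentre; the only stereo-element on the route is the E alkene of 7 and 9, which step 5 removes. 2-Fluoro-4-iodobenzaldehyde, 5-bromo-2-fluorobenzaldehyde, 3-ethynylphenol and tributyl(vinyl)stannane are taken as catalogue compounds. Ring labels: A = trisubstituted ring with OH meta to its CH2CH2 arm; B = meta-phenylene; C = para-phenylene; D = trisubstituted ring with OH para to its CH2CH2 arm.

Step 1
Reactants: 1 4-bromophenol; 2 2-fluoro-4-iodobenzaldehyde
Product: 3 2-(4-bromophenoxy)-4-iodobenzaldehyde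
Conditions: K2CO3, DMF, 90 °C
Reagents that add atoms: none
Why: Intermolecular SNAr (addition–elimination) in which the ortho formyl group stabilises the Meisenheimer adduct, so the phenoxide displaces fluoride far faster than the iodide para to the formyl group, giving the ring C–O–ring D ether.

Step 2
Reactants: 4 5-bromo-2-fluorobenzaldehyde; 5 tributyl(vinyl)stannane
Product: 6 2-fluoro-5-vinylbenzaldehyde
Conditions: Pd(PPh3)4 (cat.), toluene, 100 °C
Reagents that add atoms: none
Why: Stille vinylation of the aryl bromide under neutral conditions, which should leave the base-sensitive ortho-fluorobenzaldehyde unit untouched.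

Step 3
Reactants: 3 2-(4-bromophenoxy)-4-iodobenzaldehyde; 6 2-fluoro-5-vinylbenzaldehyde
Product: 7 2-(4-bromophenoxy)-4-[(E)-2-(4-fluoro-3-formylphenyl)ethenyl]benzaldehyde
Conditions: Pd(OAc)2 (cat.), n-Bu4NCl, NaHCO3, DMF, 60 °C
Reagents that add atoms: none
Why: Heck reaction under ligand-free phase-transfer conditions, in which oxidative addition at the C–I bond para to the formyl group is much faster than at the electron-rich C–Br bond, and syn β-hydride elimination should give the E stilbene that joins rings D and A.

Step 4
Reactants: 7 2-(4-bromophenoxy)-4-[(E)-2-(4-fluoro-3-formylphenyl)ethenyl]benzaldehyde; 8 3-ethynylphenol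
Product: 9 4-[(E)-2-(4-fluoro-3-formylphenyl)ethenyl]-2-{4-[(3-hydroxyphenyl)ethynyl]phenoxy}benzaldehyde
Conditions: PdCl2(PhCN)2 (cat.), P(t-Bu)3 (cat.), CuI (cat.), i-Pr2NH, dioxane, rt
Reagents that add atoms: none
Why: Sonogashira coupling of the aryl bromide at room temperature with the bulky electron-rich phosphine, where the copper acetylide outcompetes the unreactive 1,2-diarylethene, the free phenol is tolerated and the hindered amine base is too weak to start SNAr at the C–F bond.

Step 5
Reactants: 9 4-[(E)-2-(4-fluoro-3-formylphenyl)ethenyl]-2-{4-[(3-hydroxyphenyl)ethynyl]phenoxy}benzaldehyde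
Product: 10 4-[2-(4-fluoro-3-formylphenyl)ethyl]-2-{4-[2-(3-hydroxyphenyl)ethyl]phenoxy}benzaldehyde
Conditions: H2 (1 atm), 10% Pd/C, Ph2S (cat.), EtOAc, rt
Reagents that add atoms: none
Why: Heterogeneous catalytic hydrogenation over sulfide-poisoned palladium, which should saturate the alkyne and the alkene to the two ethano bridges while aryl aldehydes, the C–F bond and the diaryl ether are left intact.

Step 6
Reactants: 10 4-[2-(4-fluoro-3-formylphenyl)ethyl]-2-{4-[2-(3-hydroxyphenyl)ethyl]phenoxy}benzaldehyde
Product: 11 macrocyclic dialdehyde (the target skeleton with a formyl group in place of each hydroxyl group)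
Conditions: K2CO3, DMF, 110 °C, slow addition of 10 to about 2 mM
Reagents that add atoms: none
Why: Intramolecular SNAr (addition–elimination): carbonate deprotonates the ring-B phenol, the phenoxide adds ipso to the C–F carbon of ring A to give a Meisenheimer adduct stabilised by the ortho formyl group, and loss of fluoride restores the arene. The closest known reaction type is the fluoride-displacement macrocyclisation used for macrocyclic diaryl ethers with nitro-activated fluoroarenes, here run with the weaker but well-precedented ortho-formyl activation of 2-fluorobenzaldehydes. The one ring closed is the 20-membered macrocycle, formed end to end by C–O bond formation through exo attack at the aryl carbon, helped by the two flexible ethano bridges. No stereocentre is formed. The selectivity needed is ring closure over intermolecular etherification and attack at the correct carbon: the substrate has a single phenol and a single C–F bond, the only other activated position (the aryloxy carbon of ring D) bears a poor leaving group, and slow addition at high dilution should suppress oligomers.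

Step 7
Reactants: 11 macrocyclic dialdehyde
Product: 13 CNP0329842.0 (macrocyclic bis(bibenzyl) diphenol), via macrocyclic bis-formate 12 (not isolated)
Conditions: mCPBA, CH2Cl2, rt; then K2CO3 (cat.), MeOH, rt
Reagents that add atoms: mCPBA O=C(OO)c1cccc(Cl)c1
Why: Double Baeyer–Villiger (Dakin-type) oxidation in which each Criegee adduct of a 2-aryloxybenzaldehyde should rearrange with migration of the electron-rich aryl group to an aryl formate, and methanolysis then frees both phenols, while diaryl ethers and benzylic CH2 groups are inert to the peracid.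

Compound list
1 | 4-bromophenol | Oc1ccc(Br)cc1 | starting material
2 | 2-fluoro-4-iodobenzaldehyde | O=Cc1ccc(I)cc1F | starting material
3 | 2-(4-bromophenoxy)-4-iodobenzaldehyde | O=Cc1ccc(I)cc1Oc1ccc(Br)cc1 | intermediate
4 | 5-bromo-2-fluorobenzaldehyde | O=Cc1cc(Br)ccc1F | starting material
5 | tributyl(vinyl)stannane | C=C[Sn](CCCC)(CCCC)CCCC | starting material
6 | 2-fluoro-5-vinylbenzaldehyde | C=Cc1ccc(F)c(C=O)c1 | intermediate
7 | 2-(4-bromophenoxy)-4-[(E)-2-(4-fluoro-3-formylphenyl)ethenyl]benzaldehyde | O=Cc1ccc(/C=C/c2ccc(F)c(C=O)c2)cc1Oc1ccc(Br)cc1 | intermediate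
8 | 3-ethynylphenol | C#Cc1cccc(O)c1 | starting material
9 | 4-[(E)-2-(4-fluoro-3-formylphenyl)ethenyl]-2-{4-[(3-hydroxyphenyl)ethynyl]phenoxy}benzaldehyde | O=Cc1ccc(/C=C/c2ccc(F)c(C=O)c2)cc1Oc1ccc(C#Cc2cccc(O)c2)cc1 | intermediate
10 | 4-[2-(4-fluoro-3-formylphenyl)ethyl]-2-{4-[2-(3-hydroxyphenyl)ethyl]phenoxy}benzaldehyde | O=Cc1ccc(CCc2ccc(F)c(C=O)c2)cc1Oc1ccc(CCc2cccc(O)c2)cc1 | intermediate
11 | macrocyclic dialdehyde (target skeleton, CHO in place of each OH) | O=Cc1cc2ccc1Oc1cccc(c1)CCc1ccc(cc1)Oc1cc(ccc1C=O)CC2 | intermediate
12 | macrocyclic bis-formate (target with both OH groups as formate esters) | O=COc1cc2ccc1Oc1cccc(c1)CCc1ccc(cc1)Oc1cc(ccc1OC=O)CC2 | intermediate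
13 | CNP0329842.0, macrocyclic bis(bibenzyl) diphenol | Oc1cc2ccc1Oc1cccc(c1)CCc1ccc(cc1)Oc1cc(ccc1O)CC2 | target

Total step count: 7. Longest linear sequence: 6 steps (1, 3, 4, 5, 6, 7).

Steps most likely to fail

Step 6. Intermolecular etherification may outrun ring closure and give oligomers. Fluoride displacement may also be slow at a carbon that has only one activating group and a para alkyl donor, so that the aldehydes degrade on long heating with base. The fallback closes the same ring by C–C instead of C–O bond formation; it sets out from 7 and comes back at 11. Hydrogenation of the stilbene of 7 (Pd/C, Ph2S, H2; aryl bromide and aldehydes retained) should give 2-(4-bromophenoxy)-4-[2-(4-fluoro-3-formylphenyl)ethyl]benzaldehyde F1. Intermolecular SNAr of F1 with an excess of purchased 3-vinylphenol (C=Cc1cccc(O)c1; K2CO3, DMF, 90 °C) should give 2-(4-bromophenoxy)-4-{2-[3-formyl-4-(3-vinylphenoxy)phenyl]ethyl}benzaldehyde F2. An intramolecular Heck reaction at high dilution (Pd2(dba)3, P(t-Bu)3, Cy2NMe, dioxane, 80 °C) would then close the 20-membered ring as the macrocyclic E-stilbene dialdehyde F3, and hydrogenation of F3 (Pd/C, Ph2S, H2) returns to 11.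

Step 5. The formyl groups may be over-reduced, the C–F bond may be hydrogenolysed, or the reduction may stall at the alkene stage under the poisoned catalyst. The fallback masks the aldehydes; it sets out from 9 and comes back at 10. Acetalisation of 9 (ethylene glycol, TsOH, toluene, water removal) should give the bis(1,3-dioxolane) enyne F4. Ordinary hydrogenation (H2, Pd/C, EtOAc) would give the saturated bis(1,3-dioxolane) F5, and aqueous HCl in THF releases 10.

Step 7. Hydride instead of aryl migration may occur at the less electron-rich ring-A aldehyde and give a carboxylic acid, or the freed electron-rich phenols may be over-oxidised. The fallback goes through methyl ketones, where aryl migrates reliably in preference to methyl; it sets out from 11 and comes back at 13. Addition of MeMgBr (THF, 0 °C) should give the macrocyclic bis(1-hydroxyethyl) compound F6 as a diastereomer mixture. Dess–Martin oxidation would give the macrocyclic diacetyl compound F7, and Baeyer–Villiger oxidation (mCPBA, cat. TFA, CH2Cl2) the macrocyclic diacetate F8. Methanolysis of F8 (K2CO3, MeOH) delivers 13.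

Further compounds
F1 | step 6 | 2-(4-bromophenoxy)-4-[2-(4-fluoro-3-formylphenyl)ethyl]benzaldehyde | O=Cc1ccc(CCc2ccc(F)c(C=O)c2)cc1Oc1ccc(Br)cc1
F2 | step 6 | 2-(4-bromophenoxy)-4-{2-[3-formyl-4-(3-vinylphenoxy)phenyl]ethyl}benzaldehyde | O=Cc1ccc(CCc2ccc(Oc3cccc(C=C)c3)c(C=O)c2)cc1Oc1ccc(Br)cc1
F3 | step 6 | macrocyclic E-stilbene dialdehyde (11 with a trans CH=CH between rings B and C) | O=Cc1cc2ccc1Oc1cccc(c1)/C=C/c1ccc(cc1)Oc1cc(ccc1C=O)CC2
F4 | step 5 | bis(1,3-dioxolane) of 9 | C1COC(O1)c1ccc(/C=C/c2ccc(F)c(C3OCCO3)c2)cc1Oc1ccc(C#Cc2cccc(O)c2)cc1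
F5 | step 5 | bis(1,3-dioxolane) of 10 | C1COC(O1)c1ccc(CCc2ccc(F)c(C3OCCO3)c2)cc1Oc1ccc(CCc2cccc(O)c2)cc1
F6 | step 7 | macrocyclic bis(1-hydroxyethyl) compound (diastereomer mixture) | CC(O)c1cc2ccc1Oc1cccc(c1)CCc1ccc(cc1)Oc1cc(ccc1C(C)O)CC2
F7 | step 7 | macrocyclic diacetyl compound | CC(=O)c1cc2ccc1Oc1cccc(c1)CCc1ccc(cc1)Oc1cc(ccc1C(C)=O)CC2
F8 | step 7 | macrocyclic diacetate of 13 | CC(=O)Oc1cc2ccc1Oc1cccc(c1)CCc1ccc(cc1)Oc1cc(ccc1OC(C)=O)CC2
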